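**Retrosynthetic overview**
- Bromophycolide E ⇐ methanolysis of its 4'-O-acetyl-11-O-trifluoroacetyl derivative ⇐ transannular bromonium-ene cyclization (C2–C7 bond, C6–Br, exocyclic C3=CH2) of a 19-membered geranylgeranyl benzoate macrolide.
- C10–Br/C11–OH ⇐ anti bromohydration of the C10=C11 olefin of that macrolide, done before the carbocyclization so that only the C6=C7 bromonium can start a ring closure.
- Macrolide ⇐ Mitsunobu macrolactonization (C14–O bond, inversion at C14) of the seco acid.
- C14 carbinol ⇐ Shi epoxidation of the terminal olefin (first stereocentre), then epoxide-to-allylic-alcohol isomerization.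
- Skeleton ⇐ ortho C-alkylation of methyl 4-hydroxybenzoate with geranylgeranyl bromide. Ring order: 19-membered macrolactone first, cyclohexane second (the macrocycle contracts to 15 members).

Assumption: (2E,6E,10E)-geranylgeraniol and methyl 4-hydroxybenzoate are the commercial achiral starting materials; chain carbons are numbered C1 (benzylic) to C16, arene carbons are primed (C1' carries the carboxyl, C4' the oxygen).

**Route**

Step 1
Reactants: 1 (2E,6E,10E)-geranylgeraniol
Product: 2 (2E,6E,10E)-geranylgeranyl bromide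
Conditions: PBr3 (0.4 equiv), Et2O, −10 °C, 30 min; used crude
Reagents that add atoms: phosphorus tribromide BrP(Br)Br
Why: Conversion of a primary allylic alcohol into the allylic bromide (SN2 on the bromophosphite) leaves the trisubstituted olefins untouched and keeps the 2E geometry at low temperature.

Step 2
Reactants: 2 (2E,6E,10E)-geranylgeranyl bromide; 3 methyl 4-hydroxybenzoate
Product: 5 methyl 3-geranylgeranyl-4-hydroxybenzoate, via sodium 4-(methoxycarbonyl)phenolate 4 (not isolated)
Conditions: 3 (3 equiv), NaH (3 equiv), toluene, 23 °C, 1 h; then 2, 23 °C, 16 h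
Reagents that add atoms: none
Why: Phenolate ortho-C-alkylation: in a non-polar solvent the tight sodium ion pair shields oxygen, so the allylic bromide is attacked by the ortho carbon (SN2, unrearranged, 2E kept); the two ortho positions are equivalent and excess phenolate suppresses dialkylation.

Step 3
Reactants: 5 methyl 3-geranylgeranyl-4-hydroxybenzoate
Product: 6 methyl 3-[(2E,6E,10E,14R)-14,15-epoxygeranylgeranyl]-4-hydroxybenzoate
Conditions: 1,2:4,5-di-O-isopropylidene-β-D-erythro-2,3-hexodiulo-2,6-pyranose (0.3 equiv), KHSO5 (0.8 equiv, as 2KHSO5·KHSO4·K2SO4), K2CO3, Bu4NHSO4 (cat.), MeCN/CH2(OMe)2/aq. Na2B4O7 buffer (pH 10.5), −5 °C, about 50% conversion; 5 recycled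
Reagents that add atoms: potassium peroxymonosulfate [K+].[O-]S(=O)(=O)OO
Why: Shi asymmetric epoxidation: the chiral dioxirane reacts first with the terminal gem-dimethyl olefin (the least hindered trisubstituted olefin) and its spiro transition state delivers oxygen to the face that gives the 14R epoxide, setting the first stereocentre by catalysis.

Step 4
Reactants: 6 methyl 3-[(2E,6E,10E,14R)-14,15-epoxygeranylgeranyl]-4-hydroxybenzoate
Product: 7 methyl 4-hydroxy-3-[(2E,6E,10E,14R)-14-hydroxy-3,7,11,15-tetramethylhexadeca-2,6,10,15-tetraen-1-yl]benzoate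
Conditions: Et2Al(NC9H18) (diethylaluminium 2,2,6,6-tetramethylpiperidide, 5 equiv, from LiNC9H18 + Et2AlCl), toluene, 0 °C, 2 h; aq. potassium sodium tartrate
Reagents that add atoms: none
Why: Aluminium amide-mediated epoxide-to-allylic-alcohol isomerization: the bulky amide removes a methyl proton in a cyclic syn elimination that breaks only the C15–O bond, so C14 keeps its R configuration and the isopropenyl carbinol is formed.

Step 5
Reactants: 7 methyl 4-hydroxy-3-[(2E,6E,10E,14R)-14-hydroxy-3,7,11,15-tetramethylhexadeca-2,6,10,15-tetraen-1-yl]benzoate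
Product: 8 4-hydroxy-3-[(2E,6E,10E,14R)-14-hydroxy-3,7,11,15-tetramethylhexadeca-2,6,10,15-tetraen-1-yl]benzoic acid
Conditions: KOH (2 M aq.), MeOH/THF, 65 °C; then 1 M HCl, 0 °C, to pH 4
Reagents that add atoms: potassium hydroxide [K+].[OH-]
Why: Saponification of the methyl benzoate (acyl–oxygen cleavage by hydroxide); the allylic alcohol, the skipped triene and the C14 stereocentre are inert to base.

Step 6
Reactants: 8 4-hydroxy-3-[(2E,6E,10E,14R)-14-hydroxy-3,7,11,15-tetramethylhexadeca-2,6,10,15-tetraen-1-yl]benzoic acid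
Product: 9 (2E,6E,10E,14S)-19-membered macrolactone with free phenol
Conditions: PPh3 (4 equiv), DIAD (4 equiv), toluene/THF 10:1, 0.002 M (8 added over 8 h), 0 → 23 °C
Reagents that add atoms: none
Why: Mitsunobu macrolactonization at high dilution: the carboxylic acid, far more acidic than the phenol, is the pronucleophile and displaces the C14 oxyphosphonium by SN2, so 14R is inverted to the 14S ester of the target.

Step 7
Reactants: 9 (2E,6E,10E,14S)-19-membered macrolactone with free phenol
Product: 10 4'-O-acetyl macrolactone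
Conditions: Ac2O, pyridine, 4-(dimethylamino)pyridine (5 mol %), CH2Cl2, 0 °C
Reagents that add atoms: acetic anhydride CC(=O)OC(C)=O
Why: Nucleophile-catalysed acylation of the only free OH deactivates the arene and the phenol oxygen toward the electrophilic bromine used in the next two steps.

Step 8
Reactants: 10 4'-O-acetyl macrolactone
Product: 11 (10R,11S,14S)-10-bromo-11-hydroxy macrolactone acetate
Conditions: NBS (1.0 equiv), THF/H2O 3:1, 0 °C, dark, 20 min; HPLC separation
Reagents that add atoms: N-bromosuccinimide O=C1CCC(=O)N1Br; water O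
Why: Electrophilic bromohydration: Markovnikov anti opening of the bromonium by water puts Br on C10 and OH on C11, and the E olefin geometry fixes the relative configuration as 10R,11S (or its 10S,11R counterpart, which is separated); C10=C11 is favoured only modestly, as the trisubstituted olefin nearest the polar lactone and farthest from the hindered aryl end.

Step 9
Reactants: 11 (10R,11S,14S)-10-bromo-11-hydroxy macrolactone acetate
Product: 13 4'-O-acetyl-11-O-trifluoroacetylbromophycolide E, via 11-O-trifluoroacetate 12 (not isolated)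
Conditions: (CF3CO)2O, pyridine, CH2Cl2, −20 °C; evaporate, filter in pentane; then (R)-[3,3'-(2,4,6-iPr3C6H2)2-BINOL]P(=S)NH[3,5-(CF3)2C6H3] (10 mol %), NBS (1.1 equiv), toluene/CH2Cl2 4:1, −78 → −50 °C; fast chromatography on deactivated silica
Reagents that add atoms: trifluoroacetic anhydride O=C(OC(=O)C(F)(F)F)C(F)(F)F; N-bromosuccinimide O=C1CCC(=O)N1Br
Why: Proposed new method: a chiral Lewis-base-catalysed transannular bromonium-ene cyclization inside a macrolide, run after in-flask trifluoroacetylation of the tertiary OH so that it cannot close a bromo-tetrahydropyran onto C7; the thiophosphoramide sulfur takes Br+ from NBS and shuttles it reversibly between the olefins, but only the C6=C7 bromonium has a π-partner (C2=C3) placed for a chair-like six-membered closure (C10=C11 is already a bromohydrin ester, the C2=C3 bromonium has no nucleophile in reach), C2 adds to C7 anti to bromine, and the C3 cation loses a proton from its methyl group to the catalyst-bound succinimide anion to give the exocyclic methylene; the E,E geometry fixes the relative configuration (Br and C8 equatorial, C7 methyl axial, benzyl equatorial) and the catalyst selects the C6=C7 face that gives 2R,6S,7S; the closest known reaction types are chiral thiophosphoramide- or phosphoramidite-promoted bromocyclization of acyclic geranyl arenes with arene termination and stoichiometric bromosulfonium polyene cyclization.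

Step 10
Reactants: 13 4'-O-acetyl-11-O-trifluoroacetylbromophycolide E
Product: 14 bromophycolide E
Conditions: KHCO3, MeOH, 0 → 23 °C
Reagents that add atoms: none
Why: Mild base-catalysed methanolysis removes the two activated esters (aryl acetate and trifluoroacetate), while the alkyl benzoate lactone, both C–Br bonds, the bromohydrin and all six stereocentres are untouched.

**Compound list**
1 | (2E,6E,10E)-3,7,11,15-tetramethylhexadeca-2,6,10,14-tetraen-1-ol (geranylgeraniol) | CC(C)=CCC/C(C)=C/CC/C(C)=C/CC/C(C)=C/CO | starting material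
2 | (2E,6E,10E)-1-bromo-3,7,11,15-tetramethylhexadeca-2,6,10,14-tetraene (geranylgeranyl bromide) | CC(C)=CCC/C(C)=C/CC/C(C)=C/CC/C(C)=C/CBr | intermediate
3 | methyl 4-hydroxybenzoate | COC(=O)c1ccc(O)cc1 | starting material
4 | sodium 4-(methoxycarbonyl)phenolate | COC(=O)c1ccc([O-])cc1.[Na+] | intermediate
5 | methyl 4-hydroxy-3-[(2E,6E,10E)-3,7,11,15-tetramethylhexadeca-2,6,10,14-tetraen-1-yl]benzoate | COC(=O)c1ccc(O)c(C/C=C(\C)CC/C=C(\C)CC/C=C(\C)CCC=C(C)C)c1 | intermediate
6 | methyl 3-{(2E,6E,10E)-13-[(2R)-3,3-dimethyloxiran-2-yl]-3,7,11-trimethyltrideca-2,6,10-trien-1-yl}-4-hydroxybenzoate (14R epoxide) | COC(=O)c1ccc(O)c(C/C=C(\C)CC/C=C(\C)CC/C=C(\C)CC[C@H]2OC2(C)C)c1 | intermediate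
7 | methyl 4-hydroxy-3-[(2E,6E,10E,14R)-14-hydroxy-3,7,11,15-tetramethylhexadeca-2,6,10,15-tetraen-1-yl]benzoate | COC(=O)c1ccc(O)c(C/C=C(\C)CC/C=C(\C)CC/C=C(\C)CC[C@@H](O)C(C)=C)c1 | intermediate
8 | 4-hydroxy-3-[(2E,6E,10E,14R)-14-hydroxy-3,7,11,15-tetramethylhexadeca-2,6,10,15-tetraen-1-yl]benzoic acid | OC(=O)c1ccc(O)c(C/C=C(\C)CC/C=C(\C)CC/C=C(\C)CC[C@@H](O)C(C)=C)c1 | intermediate
9 | (2E,6E,10E,14S)-19-membered macrolactone: the C1' carboxyl of the 4'-hydroxy-3'-alkylbenzoate esterifies O14 of the 3,7,11-trimethyl-14-(prop-1-en-2-yl)tetradeca-2,6,10-triene chain; phenol free | C=C(C)[C@@H]1CC/C(C)=C/CC/C(C)=C/CC/C(C)=C/Cc2cc(ccc2O)C(=O)O1 | intermediate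
10 | 4'-O-acetate of 9 | C=C(C)[C@@H]1CC/C(C)=C/CC/C(C)=C/CC/C(C)=C/Cc2cc(ccc2OC(C)=O)C(=O)O1 | intermediate
11 | (2E,6E,10R,11S,14S)-10-bromo-11-hydroxy-10,11-dihydro derivative of 10 | C=C(C)[C@@H]1CC[C@](C)(O)[C@H](Br)CC/C(C)=C/CC/C(C)=C/Cc2cc(ccc2OC(C)=O)C(=O)O1 | intermediate
12 | 11-O-trifluoroacetate of 11 | C=C(C)[C@@H]1CC[C@](C)(OC(=O)C(F)(F)F)[C@H](Br)CC/C(C)=C/CC/C(C)=C/Cc2cc(ccc2OC(C)=O)C(=O)O1 | intermediate
13 | 4'-O-acetyl-11-O-trifluoroacetylbromophycolide E (2R,6S,7S,10R,11S,14S; cyclohexane C2–C7, Br on C6 and C10, exocyclic C3=CH2) | C=C(C)[C@@H]1CC[C@](C)(OC(=O)C(F)(F)F)[C@H](Br)CC[C@@]2(C)[C@H](Cc3cc(ccc3OC(C)=O)C(=O)O1)C(=C)CC[C@@H]2Br | intermediate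
14 | bromophycolide E (2R,6S,7S,10R,11S,14S in chain numbering) | C=C(C)[C@@H]1CC[C@](C)(O)[C@H](Br)CC[C@@]2(C)[C@H](Cc3cc(ccc3O)C(=O)O1)C(=C)CC[C@@H]2Br | target

**Step count and risks**

Total steps: 10. Longest linear sequence: 10 (from 1 to 14).

The three steps most likely to fail are 3, 8 and 9.

Step 3 asks one of four trisubstituted olefins to react first, and it runs with a phenolate present; internal mono-epoxides and over-oxidation are the expected losses. If site selectivity or ee is too low, the fallback sets out from 5 and changes both the way the terminus is addressed and the way the stereocentre is set. NBS in THF/H2O at 0 °C, which attacks the exposed chain terminus in aqueous medium, gives racemic methyl 3-[(2E,6E,10E)-14-bromo-15-hydroxy-3,7,11,15-tetramethylhexadeca-2,6,10-trien-1-yl]-4-hydroxybenzoate F1. K2CO3 in MeOH closes it to the racemic 14,15-epoxide of 5 F2. Et2Al(NC9H18) as in step 4 gives the racemic allylic alcohol corresponding to 7 F3. Dess–Martin periodinane (NaHCO3, CH2Cl2) gives methyl 4-hydroxy-3-[(2E,6E,10E)-3,7,11,15-tetramethyl-14-oxohexadeca-2,6,10,15-tetraen-1-yl]benzoate F4. Reduction with (S)-1-methyl-3,3-diphenyltetrahydro-1H,3H-pyrrolo[1,2-c][1,3,2]oxazaborole (20 mol %) and catecholborane in toluene at −78 °C, with the isopropenyl group acting as the large substituent, returns to the route at 7 with the 14R configuration.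

Step 8 has no strong bias between C10=C11 and C6=C7, and none between the two faces of a flexible 19-membered ring. A mixture of regio- and diastereomers is therefore likely and the yield of 11 may be low. The fallback sets out from 10 and reverses the order of the two bromonium events. Et2SBr·SbCl5Br in MeNO2 at −25 °C closes the carbocycle first, giving 4'-O-acetyl-10-debromo-11-deoxy-10,11-didehydrobromophycolide E F5; products initiated at C10=C11 are separated. NBS in THF/H2O then meets a single trisubstituted olefin held in a more rigid 15-membered ring and gives 4'-O-acetylbromophycolide E F6. KHCO3 in MeOH then rejoins the route at 14. No trifluoroacetate is needed in this order.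

Step 9, the proposed new reaction, can fail in three ways. The chiral catalyst may not override the macrocycle's own facial preference; the enantiomeric catalyst is then tried. The C3 cation may lose a ring proton and give endocyclic olefin isomers. Bromine may be diverted to the isopropenyl group, assisted by the neighbouring benzoate. The fallback uses known chemistry and replaces catalyst control by substrate control plus separation. It sets out from 12, made from 11 exactly as in step 9, and treats it with stoichiometric Et2SBr·SbCl5Br (1.1 equiv) in MeNO2 at −25 °C for 5 min, the established reagent for bromonium polyene cyclization. The 2R,6S,7S product is separated from its ring diastereomer and olefin isomers by HPLC, and the route is rejoined at 13. This fallback makes no compound outside the list (none F0).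

Further compounds
F1 | step 3 | racemic methyl 3-[(2E,6E,10E)-14-bromo-15-hydroxy-3,7,11,15-tetramethylhexadeca-2,6,10-trien-1-yl]-4-hydroxybenzoate | COC(=O)c1ccc(O)c(C/C=C(\C)CC/C=C(\C)CC/C=C(\C)CCC(Br)C(C)(C)O)c1
F2 | step 3 | racemic methyl 3-[(2E,6E,10E)-14,15-epoxy-3,7,11,15-tetramethylhexadeca-2,6,10-trien-1-yl]-4-hydroxybenzoate | COC(=O)c1ccc(O)c(C/C=C(\C)CC/C=C(\C)CC/C=C(\C)CCC2OC2(C)C)c1
F3 | step 3 | racemic methyl 4-hydroxy-3-[(2E,6E,10E)-14-hydroxy-3,7,11,15-tetramethylhexadeca-2,6,10,15-tetraen-1-yl]benzoate | COC(=O)c1ccc(O)c(C/C=C(\C)CC/C=C(\C)CC/C=C(\C)CCC(O)C(C)=C)c1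
F4 | step 3 | methyl 4-hydroxy-3-[(2E,6E,10E)-3,7,11,15-tetramethyl-14-oxohexadeca-2,6,10,15-tetraen-1-yl]benzoate | COC(=O)c1ccc(O)c(C/C=C(\C)CC/C=C(\C)CC/C=C(\C)CCC(=O)C(C)=C)c1
F5 | step 8 | 4'-O-acetyl-10-debromo-11-deoxy-10,11-didehydrobromophycolide E (2R,6S,7S,10E,14S) | C=C(C)[C@@H]1CC/C(C)=C/CC[C@@]2(C)[C@H](Cc3cc(ccc3OC(C)=O)C(=O)O1)C(=C)CC[C@@H]2Br
F6 | step 8 | 4'-O-acetylbromophycolide E (2R,6S,7S,10R,11S,14S) | C=C(C)[C@@H]1CC[C@](C)(O)[C@H](Br)CC[C@@]2(C)[C@H](Cc3cc(ccc3OC(C)=O)C(=O)O1)C(=C)CC[C@@H]2Br
F0 | step 9 | none | none
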